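Whatever happens in a flask, the coupling partner charged must be found again: free, in target, or lost.

| flask | substrate | coupling partner | remark | time |
|---|---|---|---|---|
| north | 0.20 M (fed, over 0.60 h) | 0.16 M | run made earlier |  |
| east | 0.20 M (fed, over 0.60 h) | 0.36 M | run made earlier |  |
| elm | 0.20 M (fed, over 0.60 h) | 0.240 M |  | 4.0 d |
| larch | 0.20 M (fed, over 1.2 h) | 0.240 M |  | 4.0 d |
| oak | 0.20 M (fed, over 2.5 h) | 0.240 M |  | 4.0 d |

| run | time / d | target / % |
|---|---|---|
| north | 0.625 | 65.5 |
| north | 1.25 | 66.7 |
| north | 1.67 | 67.1 |
| north | 2.50 | 67.1 |
| north | 3.00 | 67.2 |
| north | 4.00 | 66.3 |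
| east | 0.333 | 90.3 |
| east | 0.500 | 94.8 |
| east | 0.833 | 96.3 |
| east | 1.04 | 97.0 |
| east | 1.67 | 97.5 |
| east | 2.50 | 97.0 |
| east | 4.00 | 97.2 |

(scatter of a reading: 0.5 percentage points)

- "hardly changes" means that all values lie within two and a half points (for a concentration: within two and a half percent of the largest)

1. [target] at the end for elm, larch, oak, in this order
2. how the row runs (rises all the way / rises, then falls / falls, then rises / falls all the way / hardly changes)

North's target stays flat near 67.1% of the substrate, which is 0.134 M from 0.16 M of partner. I read that plateau as no free partner, the limiting reagent, with 0.0258 M lost and 0.0658 M of substrate stranded.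

I take the loss as first order in partner. Coupling and loss then draw on partner at a rate ratio of substrate over one constant, the break-even substrate, at which both rates are equal. Summed along a run, lost = break-even × ln(substrate charged / substrate left), so north gives 0.0232 M.

With the whole elm charge in, the ratio would be 8.62. Falling substrate slows coupling, and the ln term adds up that slowing. A first trial for elm leaves 0.0166 M of substrate, and one correction leaves 0.0171 M. The ratio then ends at 0.737, and my elm target is 0.183 M.

A steady feed delays substrate by half the feed time on average. The price of that delay needs the loss rate. East at 0.333 d stands 0.0138 M short of its plateau, with partner near 0.117 M. Its logarithmic mean partner, 0.216 M, replaces the curve and gives a loss rate of 0.894 d⁻¹. In my estimate for elm, a share 0.424 of partner lost to delay is target forgone, so each hour of mean delay costs about 0.00379 M h⁻¹ of target. Oak's mean delay stands 0.950 h beyond elm's, so I expect the row to hardly change.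

The forecast says 0.172 M, 0.169 M, 0.163 M, falls all the way: “Slower feeding lets partner decay before substrate arrives”.

The flask gives 0.182 M, 0.180 M, 0.178 M, and the row hardly changes. Elm ends with 7.62% of its substrate left, oak with 9.64%.

    substrate + coupling partner → target (k = 5.70 × 10⁻⁴ M⁻¹ s⁻¹)
    substrate + 2 coupling partner → side product (k = 7.90 × 10⁻⁵ M⁻² s⁻¹)
    coupling partner → decomposed reagent (k = 1.10 × 10⁻⁵ s⁻¹)

Now take elm, using the break-even substrate once more. With the 0.0152 M of substrate that elm ends on, the summed rule gives 0.0598 M of partner outside target, and elm's flask has 0.0580 M outside target.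

All runs are calculated on assumed constants, noise included.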